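**Retrosynthetic overview**

- The target is (2S)-5,7,3',4',5'-pentamethoxyflavanone. The last step only unmasks C4=O from a spiro-1,3-dithiane, a temporary ring that keeps the base-labile β-aryloxy ketone away from base.
- C3–C4 and O1–C8a are cut together. This gives 2-(2-fluoro-4,6-dimethoxyphenyl)-1,3-dithiane (polarity-reversed C4) and (R)-2-(3,4,5-trimethoxyphenyl)oxirane (strained O1–C2–C3 unit). Ring C is the only ring of the target that is built, and it closes in that step.
- Enabling feature: O1–C2–C3 of ring C is the skeleton of an aryl oxirane placed 1,3 to the acyl carbon C4. C8a of ring A is ortho to C4 and meta to both the C5 and C7 methoxy groups, so a fluoride at C8a can be displaced by the alkoxide that the epoxide opening releases.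
- The dithiane comes from 1-fluoro-3,5-dimethoxybenzene (formylation, thioacetalisation). The epoxide comes from 2-bromo-1-(3,4,5-trimethoxyphenyl)ethanone (CBS reduction sets C2, then ring closure). The C2–O bond is never broken afterwards.

Key step: step 5

Assumption: 1-fluoro-3,5-dimethoxybenzene, 2-bromo-1-(3,4,5-trimethoxyphenyl)ethan-1-one and (R)-2-methyl-CBS-oxazaborolidine are taken as commercially available.

**Step 1**
Reactants: 1 1-fluoro-3,5-dimethoxybenzene
Product: 3 2-fluoro-4,6-dimethoxybenzaldehyde, via iminium salt 2 (not isolated)
Conditions: POCl3, DMF, 0 → 70 °C; then ice-water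
Reagents that add atoms: N,N-dimethylformamide CN(C)C=O; water O
Why: Vilsmeier–Haack formylation, in which the chloroiminium electrophile should attack the position para to one methoxy group and flanked by F and OMe (less crowded than the position between the two methoxy groups), and water hydrolyses the iminium salt to the aldehyde.

**Step 2**
Reactants: 3 2-fluoro-4,6-dimethoxybenzaldehyde
Product: 4 2-(2-fluoro-4,6-dimethoxyphenyl)-1,3-dithiane
Conditions: HS(CH2)3SH, BF3·OEt2 (20 mol %), CH2Cl2, 0 °C → rt
Reagents that add atoms: propane-1,3-dithiol SCCCS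
Why: Lewis acid catalysed dithioacetalisation of an aromatic aldehyde, which installs the temporary ring that later reverses the polarity of the future C4.

**Step 3**
Reactants: 5 2-bromo-1-(3,4,5-trimethoxyphenyl)ethan-1-one
Product: 6 (R)-2-bromo-1-(3,4,5-trimethoxyphenyl)ethan-1-ol
Conditions: (R)-2-methyl-CBS-oxazaborolidine (10 mol %), BH3·SMe2, THF, 0 °C; MeOH quench
Reagents that add atoms: none
Why: Corey–Bakshi–Shibata reduction, in which catalyst-bound borane delivers hydride to the ketone face fixed by turning the large aryl group away from the B-methyl group, so the (R)-catalyst should give the (R)-bromohydrin, the sense known for phenacyl halides.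

**Step 4**
Reactants: 6 (R)-2-bromo-1-(3,4,5-trimethoxyphenyl)ethan-1-ol
Product: 7 (R)-2-(3,4,5-trimethoxyphenyl)oxirane
Conditions: 2 M aq NaOH, Et2O, 0 °C → rt
Reagents that add atoms: none
Why: Intramolecular Williamson etherification (3-exo-tet displacement of the primary bromide by the alkoxide), which leaves the benzylic C–O bond untouched so the configuration is retained.

**Step 5**
Reactants: 4 2-(2-fluoro-4,6-dimethoxyphenyl)-1,3-dithiane; 7 (R)-2-(3,4,5-trimethoxyphenyl)oxirane
Product: 10 (2S)-5,7-dimethoxy-2-(3,4,5-trimethoxyphenyl)spiro[chromane-4,2'-[1,3]dithiane], via 2-lithiodithiane 8 (not isolated), via lithium alkoxide 9 (not isolated)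
Conditions: n-BuLi, THF, −78 → −40 °C; 7, DMPU, −40 °C → rt; then 65 °C
Reagents that add atoms: none
Why: Proposed new method: n-BuLi removes the dithiane C2–H of 4 to give the acyl-anion equivalent 8, which opens the strained oxirane 7 by SN2 attack at its unsubstituted CH2 (C3–C4 bond), and the lithium alkoxide 9 thereby released, deaggregated by DMPU, adds to the C–F carbon of ring A and expels LiF (O1–C8a bond), overall a formal [3+3] anionic annulation that inserts the aryl–acyl unit into the CH2–O bond of the epoxide. The closest known reaction types are the opening of terminal aryl epoxides by 2-aryl-2-lithio-1,3-dithianes and the intramolecular SNAr closure of 3-(2-fluoroaryl)propan-1-olates to chromans, and what is new is their merger in one flask with the epoxide-derived alkoxide as the only nucleophile and base of the second event. Ring C closes as a six-membered ring by ipso addition–elimination (formally a 6-exo-trig attack on C8a), helped by the Thorpe–Ingold effect of the spiro dithiane, by the two methoxy groups that stand meta to fluorine and so stabilise inductively, without donating into, the Meisenheimer-type charge at C4a, C6 and C8, and by the Li···F contact and precipitation of LiF. No stereocentre is created: C2 is brought in by 7 and keeps its spatial arrangement because its C–O bond is untouched in both events (the descriptor changes from R to S only through the CIP ranking), and the spiro carbon is not stereogenic. The selectivities needed are terminal over benzylic epoxide attack (secured by the bulk of the tertiary carbanion and the absence of a Lewis acid), dithiane over ring deprotonation between F and OMe (secured by the higher acidity of the doubly sulfur-stabilised benzylic C–H and by staying at or below −40 °C, where a stray aryllithium can still hand over its charge by proton transfer before it loses LiF), and closure on C–F instead of the other ortho carbon C–OMe (secured by the far higher SNAr reactivity of fluoride). Because C4 stays masked, retro-aldol cleavage and E1cB loss of the alkoxide, which would erode C2 at the ketone level, have no pathway.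

**Step 6**
Reactants: 10 (2S)-5,7-dimethoxy-2-(3,4,5-trimethoxyphenyl)spiro[chromane-4,2'-[1,3]dithiane]
Product: 11 (2S)-5,7-dimethoxy-2-(3,4,5-trimethoxyphenyl)chroman-4-one (target)
Conditions: MeI, CaCO3, MeCN/H2O (4:1), 45 °C
Reagents that add atoms: water O
Why: Alkylative dithiane hydrolysis, in which S-methylation makes sulfur a leaving group and water captures the thionium ion stabilised by the 5,7-dimethoxyaryl ring, while the non-oxidising, CaCO3-buffered medium spares the electron-rich rings and avoids the base-induced ring opening that would racemise C2.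

**Compound list**

| No. | Name | SMILES | Role |
|---|---|---|---|
| 1 | 1-fluoro-3,5-dimethoxybenzene | COc1cc(F)cc(OC)c1 | starting material |
| 2 | (2-fluoro-4,6-dimethoxybenzylidene)dimethyliminium dichlorophosphate | COc1cc(F)c(C=[N+](C)C)c(OC)c1.[O-]P(=O)(Cl)Cl | intermediate |
| 3 | 2-fluoro-4,6-dimethoxybenzaldehyde | COc1cc(F)c(C=O)c(OC)c1 | intermediate |
| 4 | 2-(2-fluoro-4,6-dimethoxyphenyl)-1,3-dithiane | COc1cc(F)c(C2SCCCS2)c(OC)c1 | intermediate |
| 5 | 2-bromo-1-(3,4,5-trimethoxyphenyl)ethan-1-one | COc1cc(C(=O)CBr)cc(OC)c1OC | starting material |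
| 6 | (R)-2-bromo-1-(3,4,5-trimethoxyphenyl)ethan-1-ol | O[C@H](c1cc(OC)c(OC)c(OC)c1)CBr | intermediate |
| 7 | (R)-2-(3,4,5-trimethoxyphenyl)oxirane | O1[C@H](c2cc(OC)c(OC)c(OC)c2)C1 | intermediate |
| 8 | 2-(2-fluoro-4,6-dimethoxyphenyl)-2-lithio-1,3-dithiane | COc1cc(F)c(C2([Li])SCCCS2)c(OC)c1 | intermediate |
| 9 | lithium (S)-2-[2-(2-fluoro-4,6-dimethoxyphenyl)-1,3-dithian-2-yl]-1-(3,4,5-trimethoxyphenyl)ethan-1-olate | [Li]O[C@H](c1cc(OC)c(OC)c(OC)c1)CC1(SCCCS1)c1c(F)cc(OC)cc1OC | intermediate |
| 10 | (2S)-5,7-dimethoxy-2-(3,4,5-trimethoxyphenyl)spiro[chromane-4,2'-[1,3]dithiane] | COc1cc(OC)c2c(c1)O[C@H](c1cc(OC)c(OC)c(OC)c1)CC21SCCCS1 | intermediate |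
| 11 | (2S)-5,7-dimethoxy-2-(3,4,5-trimethoxyphenyl)chroman-4-one | COc1cc(OC)c2c(c1)O[C@H](c1cc(OC)c(OC)c(OC)c1)CC2=O | target |

Total step count: 6
Longest linear sequence: 4 steps (steps 1, 2, 5, 6, or steps 3, 4, 5, 6)

**Steps most likely to fail**

1. **Step 5 (Proposed new method).**
   - What may go wrong: the aggregated lithium alkoxide may attack too slowly at a C–F carbon that has no conjugating acceptor. Ring lithiation next to fluorine, followed by loss of LiF, may also compete.
   - Fallback (known chemistry, sets out from 4 and 7, returns at 11): the two bond formations are separated and the ether closure is moved to the ketone oxidation level.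
   - The dithiane/epoxide opening is run without heating and quenched with aq NH4Cl. This gives (S)-2-[2-(2-fluoro-4,6-dimethoxyphenyl)-1,3-dithian-2-yl]-1-(3,4,5-trimethoxyphenyl)ethan-1-ol F1.
   - Alkylative hydrolysis (MeI, CaCO3, aq MeCN) then unmasks (S)-1-(2-fluoro-4,6-dimethoxyphenyl)-3-hydroxy-3-(3,4,5-trimethoxyphenyl)propan-1-one F2.
   - In F2 the free ortho carbonyl activates the C–F carbon. A carbonyl-activated intramolecular SNAr (K2CO3, DMF, 0 °C → rt), the closure used to make chromones and 4-quinolones from 2-fluoroaryl ketones, should give 11 directly.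

2. **Step 6.**
   - What may go wrong: S-alkylation may be sluggish at the crowded spiro centre next to the C5 methoxy group. Local acid build-up could also open ring C and erode C2.
   - Fallback (sets out from 10, returns at 11): alkylative activation is replaced by a staged oxidative one.
   - One equivalent of mCPBA (CH2Cl2, −78 °C) oxidises one sulfur much faster than the arenes. This gives (2S)-5,7-dimethoxy-2-(3,4,5-trimethoxyphenyl)spiro[chromane-4,2'-[1,3]dithiane] 1'-oxide F3, as a mixture of diastereomers at sulfur and C4.
   - F3 is hydrolysed with 1 M HCl in THF at rt to 11.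

3. **Step 3.**
   - What may go wrong: facial selectivity may be incomplete because of uncatalysed background reduction by free borane. Any loss here would be carried unchanged into the target.
   - Fallback (sets out from 5, returns at 6): asymmetric catalysis is replaced by an enzymatic kinetic resolution.
   - NaBH4 (MeOH, 0 °C) gives racemic 2-bromo-1-(3,4,5-trimethoxyphenyl)ethan-1-ol F4.
   - A lipase (Burkholderia cepacia lipase, vinyl acetate, MTBE, rt) acylates the enantiomer predicted by the empirical size rule for secondary alcohols (aryl large, CH2Br medium). That product is (S)-2-bromo-1-(3,4,5-trimethoxyphenyl)ethyl acetate F5.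
   - Unreacted 6 is left behind and is separated by chromatography.

**Further compounds**
F1 | step 5 | (S)-2-[2-(2-fluoro-4,6-dimethoxyphenyl)-1,3-dithian-2-yl]-1-(3,4,5-trimethoxyphenyl)ethan-1-ol | O[C@H](c1cc(OC)c(OC)c(OC)c1)CC1(SCCCS1)c1c(F)cc(OC)cc1OC
F2 | step 5 | (S)-1-(2-fluoro-4,6-dimethoxyphenyl)-3-hydroxy-3-(3,4,5-trimethoxyphenyl)propan-1-one | O[C@H](c1cc(OC)c(OC)c(OC)c1)CC(=O)c1c(F)cc(OC)cc1OC
F3 | step 6 | (2S)-5,7-dimethoxy-2-(3,4,5-trimethoxyphenyl)spiro[chromane-4,2'-[1,3]dithiane] 1'-oxide (mixture at S and C4) | COc1cc(OC)c2c(c1)O[C@H](c1cc(OC)c(OC)c(OC)c1)CC21SCCCS1=O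
F4 | step 3 | racemic 2-bromo-1-(3,4,5-trimethoxyphenyl)ethan-1-ol | OC(CBr)c1cc(OC)c(OC)c(OC)c1
F5 | step 3 | (S)-2-bromo-1-(3,4,5-trimethoxyphenyl)ethyl acetate | CC(=O)O[C@@H](c1cc(OC)c(OC)c(OC)c1)CBr
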